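**Plan**

Numbering: oxolane O1, C2 (syringyl), C3 (bears C9H2–O–feruloyl), C4 (bears C7'H2–guaiacyl), C5H2. The target is (2S,3R,4R), so C2/C3 are trans and C3/C4 are cis.
Retrosynthesis: cut the C9–O ester bond (ferulic acid) and return C9 to a carboxyl group. Then cut C7'–aryl (aryl Grignard on a C7' aldehyde), and finally cut C2–C3 and C4–C5 of the oxolane together.
Enabling feature: C2–O1–C5 of the oxolane ring is the C–O–C backbone of a carbonyl ylide made from a syringaldehyde ether and a CH2 terminus. The cis bonds C3–C9 and C4–C7' are the two ring bonds flanking the Z-alkene of a 2(5H)-furanone (C9 = lactone carbonyl, C7' = acetal carbon).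
Forward: the ylide precursor (four steps from syringaldehyde) and a menthyl-acetal butenolide (two steps from furfural) combine in one [3+2] event that builds the only ring of the target. The auxiliary lactone is then opened (C7' arylated and deoxygenated, C9 reduced), and the ferulate is attached last.
Stereochemistry: the acetal centre, fixed by crystallisation with (+)-menthol, sends the dipole to the opposite alkene face (absolute sense of C3 and C4). The ring alkene gives C3/C4 cis and the exo approach gives C2. The acetal centre and the C7' carbinol centre are erased later.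

Key step: step 7

**Step 1**
Reactants: 1 syringaldehyde
Product: 2 4-(benzyloxy)-3,5-dimethoxybenzaldehyde
Conditions: BnBr (1.1 equiv), K2CO3, DMF, 60 °C
Reagents that add atoms: benzyl bromide, BrCc1ccccc1
Why: Williamson ether synthesis on the acidic phenol; the benzyl ether should survive silyllithium, SO2Cl2, CsF, aqueous acid and Grignard reagent, and it leaves in step 11 together with the other benzylic C–O bonds.

**Step 2**
Reactants: 2 4-(benzyloxy)-3,5-dimethoxybenzaldehyde
Product: 3 (±)-[4-(benzyloxy)-3,5-dimethoxyphenyl][dimethyl(phenyl)silyl]methanol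
Conditions: PhMe2SiLi (1.2 equiv, stock solution in THF), THF, −78 °C; AcOH, −78 °C
Reagents that add atoms: dimethyl(phenyl)silyllithium, [Li][Si](C)(C)c1ccccc1
Why: 1,2-addition of a silyllithium to an aromatic aldehyde gives the α-hydroxysilane in one operation without metalation next to the OBn or OMe groups; cold protonation of the lithium alkoxide forestalls Brook rearrangement, the substituents on silicon are spectators, and the racemic new centre is flattened in the ylide.

**Step 3**
Reactants: 3 α-hydroxysilane
Product: 4 (±)-{[4-(benzyloxy)-3,5-dimethoxyphenyl][(methylsulfanyl)methoxy]methyl}dimethyl(phenyl)silane (methylthiomethyl ether of 3)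
Conditions: Me2S, dibenzoyl peroxide, MeCN, 0 °C
Reagents that add atoms: dimethyl sulfide, CSC
Why: Pummerer-type methylthiomethylation etherifies secondary alcohols under nearly neutral conditions, which avoids both the alkoxide (Brook rearrangement) and the strong acid that would ionise this electron-rich benzylic alcohol.

**Step 4**
Reactants: 4 methylthiomethyl ether
Product: 5 (±)-chloromethyl α-[dimethyl(phenyl)silyl]-4-(benzyloxy)-3,5-dimethoxybenzyl ether
Conditions: SO2Cl2 (1.0 equiv), CH2Cl2, −78 → 0 °C; volatiles removed in vacuo, used crude at once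
Reagents that add atoms: sulfuryl chloride, O=S(=O)(Cl)Cl
Why: chlorinolysis of an O,S-acetal is the established acid-free entry to chloromethyl ethers of acid-labile electron-rich benzylic alcohols (p-methoxybenzyl chloromethyl ether is made this way), the sulfide being far more nucleophilic than the arene at low temperature.

**Step 5**
Reactants: 6 furfural
Product: 8 5-hydroxyfuran-2(5H)-one (racemic), via furan endoperoxide 7 (not isolated)
Conditions: O2, visible light, methylene blue (cat.), MeOH, 0–20 °C
Reagents that add atoms: dioxygen, O=O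
Why: dye-sensitised singlet-oxygen [4+2] cycloaddition to the furan, followed by methanolysis of the formyl group of the endoperoxide, is the standard preparation of this pseudoacid; its stereocentre is labile and is fixed in step 6.

**Step 6**
Reactants: 8 5-hydroxyfuran-2(5H)-one; 9 (+)-menthol, (1S,2R,5S)
Product: 10 (5S)-5-{[(1S,2R,5S)-2-isopropyl-5-methylcyclohexyl]oxy}furan-2(5H)-one, (5S)-5-(d-menthyloxy)-2(5H)-furanone
Conditions: neat, 100 °C; crystallisation from petroleum ether, −20 °C; mother liquor re-equilibrated (cat. TsOH) and recrystallised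
Reagents that add atoms: none
Why: thermal acetalisation of the pseudoacid gives both acetal epimers, which interconvert under acid, and in the d-menthyl series the (5S)-epimer is the one that crystallises, so the centre is set by crystallisation-driven selection.

**Step 7**
Reactants: 5 chloromethyl α-silylbenzyl ether; 10 (5S)-5-(d-menthyloxy)-2(5H)-furanone
Product: 12 (3S,3aR,6S,6aS)-6-[4-(benzyloxy)-3,5-dimethoxyphenyl]-3-(d-menthyloxy)tetrahydro-1H,3H-furo[3,4-c]furan-1-one (cis-fused; C1 = C9 and C3 = C7' and C6 = oxolane C2), via carbonyl ylide 11 (not isolated)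
Conditions: CsF (4 equiv, flame-dried), 4 Å MS, MeCN, rt; 5 (2 equiv) added slowly by syringe pump
Reagents that add atoms: none
Why: Ionisation of the C–Cl bond and attack of fluoride on silicon amount to a 1,3-elimination that releases the non-stabilised carbonyl ylide 11, a four-electron C–O–C dipole, which adds in a concerted, suprafacial π4s+π2s manner to the electron-poor alkene of 10. The closest known reactions are the CsF-triggered [3+2] cycloadditions of α-silyl α'-chloro ethers with acrylates, maleates and fumarates, and the anti-selective additions of diazoalkanes, nitrile oxides, nitrones and azomethine ylides to 5-menthyloxy-2(5H)-furanones; here these two known halves are paired. The oxolane ring closes by intermolecular [3+2] cycloaddition, with C2–C3 and C4–C5 formed in the same event, so no separate ring-closing step is needed. C3 and C4 must come out cis because the alkene is locked Z in the five-membered lactone, and their absolute sense follows from approach of the dipole to the face opposite the menthyloxy group on the (S)-acetal carbon; C2 is set by the exo transition state of the extended (aryl-outside) ylide, in which the aryl group points away from the lactone ring and ends trans to C9 on the convex face. Regioselectivity is also needed: the donor aryl group keeps cationic character on its own carbon, so the CH2 terminus carries the larger HOMO coefficient and is the smaller end, and it should bond to the β-carbon (largest LUMO coefficient, next to the bulky acetal), leaving the aryl-bearing terminus for the α-carbon. Because the menthyl group is retained, any product of imperfect facial, regio- or exo selectivity, or of fluoride-induced epimerisation of 10, is a diastereomer of 12 and can be removed by chromatography or crystallisation.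

**Step 8**
Reactants: 12 cycloadduct
Product: 13 (3aR,6S,6aS)-6-[4-(benzyloxy)-3,5-dimethoxyphenyl]-3-hydroxytetrahydro-1H,3H-furo[3,4-c]furan-1-one (anomers at C7'; ring tautomer of the cis 4-formyl-oxolane-3-carboxylic acid)
Conditions: 2 M aq. HCl, 1,4-dioxane, 60 °C
Reagents that add atoms: water, O
Why: acid-catalysed hydrolysis of the acylal releases menthol and leaves the closed hydroxylactone, a thermodynamic sink open only to the cis isomer that keeps C4 from enolising; should C2–O1 ionise reversibly, it should re-close to the same convex-face aryl isomer.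

**Step 9**
Reactants: 14 4-bromo-2-methoxyphenol
Product: 15 1-(benzyloxy)-4-bromo-2-methoxybenzene
Conditions: BnBr, K2CO3, acetone, reflux
Reagents that add atoms: benzyl bromide, BrCc1ccccc1
Why: Williamson ether synthesis; the bromine already sits para to the phenolic oxygen and therefore fixes the guaiacyl substitution pattern that an electrophilic substitution of guaiacol could not guarantee.

**Step 10**
Reactants: 15 1-(benzyloxy)-4-bromo-2-methoxybenzene; 13 hydroxylactone
Product: 18 (3aR,6S,6aS)-3-[4-(benzyloxy)-3-methoxyphenyl]-6-[4-(benzyloxy)-3,5-dimethoxyphenyl]tetrahydro-1H,3H-furo[3,4-c]furan-1-one as a mixture of C7' epimers, via arylmagnesium bromide 16 (not isolated), via hydroxy acid 17 (not isolated)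
Conditions: Mg, THF, 40 °C; then 13 (0.35 equiv relative to 16), THF, −78 → 0 °C; 1 M HCl; cat. TsOH, CH2Cl2, rt
Reagents that add atoms: none
Why: Grignard addition to a pseudoacid, as in the preparation of 3-arylphthalides from 2-formylbenzoic acid: the first equivalent deprotonates and opens the lactol, the magnesium carboxylate is inert, the aldehyde is arylated faster than it enolises at low temperature, and acid closes the cis γ-lactone; the C7' centre forms without control and is erased in step 11.

**Step 11**
Reactants: 18 γ-aryl lactone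
Product: 19 (2S,3S,4R)-2-(4-hydroxy-3,5-dimethoxyphenyl)-4-(4-hydroxy-3-methoxybenzyl)oxolane-3-carboxylic acid
Conditions: H2 (1 atm), 10% Pd/C, EtOH–EtOAc, rt, stopped as soon as the lactone is consumed
Reagents that add atoms: none
Why: catalytic hydrogenolysis cleaves aryl benzyl ethers and the benzylic acyloxy C7'–O bond (carboxylate leaving group) faster than the benzylic dialkyl-ether bond C2–O1, which is known to survive debenzylation in 2-aryloxolane lignans; no stereocentre of the target is touched.

**Step 12**
Reactants: 19 oxolane-3-carboxylic acid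
Product: 20 (2S,3R,4R)-[2-(4-hydroxy-3,5-dimethoxyphenyl)-4-(4-hydroxy-3-methoxybenzyl)oxolan-3-yl]methanol (5-methoxylariciresinol type alcohol)
Conditions: BH3·THF (5 equiv), THF, 0 °C → rt; MeOH quench
Reagents that add atoms: none
Why: chemoselective borane reduction of a carboxylic acid through its acyloxyborane, run under non-basic conditions so that C3 cannot epimerise; the phenols only consume hydride as aryl borates, which methanol releases.

**Step 13**
Reactants: 20 primary alcohol; 21 (E)-ferulic acid
Product: 22 target, [(2S,3R,4R)-2-(4-hydroxy-3,5-dimethoxyphenyl)-4-(4-hydroxy-3-methoxybenzyl)oxolan-3-yl]methyl (E)-3-(4-hydroxy-3-methoxyphenyl)prop-2-enoate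
Conditions: PPh3 (1.3 equiv), DIAD (1.3 equiv), THF, 0 °C → rt
Reagents that add atoms: none
Why: Mitsunobu esterification, known to be chemoselective for unprotected phenolic acids with phenolic primary alcohols, because only the carboxylic acid (pKa about 4.5 against about 10 for the phenols) protonates the betaine and its carboxylate displaces the primary alkoxyphosphonium at non-stereogenic C9; the E-alkene is untouched.

**Compound list**

1 | syringaldehyde | COc1cc(C=O)cc(OC)c1O | starting material
2 | 4-(benzyloxy)-3,5-dimethoxybenzaldehyde | COc1cc(C=O)cc(OC)c1OCc1ccccc1 | intermediate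
3 | (±)-[4-(benzyloxy)-3,5-dimethoxyphenyl][dimethyl(phenyl)silyl]methanol | COc1cc(C(O)[Si](C)(C)c2ccccc2)cc(OC)c1OCc1ccccc1 | intermediate
4 | (±)-methylthiomethyl ether of 3 | COc1cc(C(OCSC)[Si](C)(C)c2ccccc2)cc(OC)c1OCc1ccccc1 | intermediate
5 | (±)-chloromethyl α-[dimethyl(phenyl)silyl]-4-(benzyloxy)-3,5-dimethoxybenzyl ether | ClCOC([Si](C)(C)c1ccccc1)c1cc(OC)c(OCc2ccccc2)c(OC)c1 | intermediate
6 | furfural | O=Cc1ccco1 | starting material
7 | 2,3,7-trioxabicyclo[2.2.1]hept-5-ene-1-carbaldehyde (furan endoperoxide, racemic) | O=CC12C=CC(OO1)O2 | intermediate (not isolated)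
8 | 5-hydroxyfuran-2(5H)-one (racemic) | O=C1C=CC(O)O1 | intermediate
9 | (+)-menthol, (1S,2R,5S) | CC(C)[C@H]1CC[C@H](C)C[C@@H]1O | starting material
10 | (5S)-5-(d-menthyloxy)-2(5H)-furanone | O=C1C=C[C@@H](O[C@H]2C[C@@H](C)CC[C@@H]2C(C)C)O1 | intermediate
11 | carbonyl ylide, 4-(benzyloxy)-3,5-dimethoxybenzylidene(methylido)oxonium | [CH2-][O+]=Cc1cc(OC)c(OCc2ccccc2)c(OC)c1 | intermediate (not isolated)
12 | (3S,3aR,6S,6aS)-6-[4-(benzyloxy)-3,5-dimethoxyphenyl]-3-(d-menthyloxy)tetrahydro-1H,3H-furo[3,4-c]furan-1-one | O=C1[C@H]2[C@@H]([C@@H](O[C@H]3C[C@@H](C)CC[C@@H]3C(C)C)O1)CO[C@@H]2c1cc(OC)c(OCc2ccccc2)c(OC)c1 | intermediate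
13 | (3aR,6S,6aS)-6-[4-(benzyloxy)-3,5-dimethoxyphenyl]-3-hydroxytetrahydro-1H,3H-furo[3,4-c]furan-1-one (anomers) | O=C1[C@H]2[C@@H](C(O)O1)CO[C@@H]2c1cc(OC)c(OCc2ccccc2)c(OC)c1 | intermediate
14 | 4-bromo-2-methoxyphenol | COc1cc(Br)ccc1O | starting material
15 | 1-(benzyloxy)-4-bromo-2-methoxybenzene | COc1cc(Br)ccc1OCc1ccccc1 | intermediate
16 | [4-(benzyloxy)-3-methoxyphenyl]magnesium bromide | COc1cc([Mg]Br)ccc1OCc1ccccc1 | intermediate (not isolated)
17 | (2S,3S,4R)-4-{[4-(benzyloxy)-3-methoxyphenyl](hydroxy)methyl}-2-[4-(benzyloxy)-3,5-dimethoxyphenyl]oxolane-3-carboxylic acid (C7' epimers) | OC(=O)[C@H]1[C@@H](C(O)c2ccc(OCc3ccccc3)c(OC)c2)CO[C@@H]1c1cc(OC)c(OCc2ccccc2)c(OC)c1 | intermediate (not isolated)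
18 | (3aR,6S,6aS)-3-[4-(benzyloxy)-3-methoxyphenyl]-6-[4-(benzyloxy)-3,5-dimethoxyphenyl]tetrahydro-1H,3H-furo[3,4-c]furan-1-one (C7' epimers) | O=C1[C@H]2[C@@H](C(c3ccc(OCc4ccccc4)c(OC)c3)O1)CO[C@@H]2c1cc(OC)c(OCc2ccccc2)c(OC)c1 | intermediate
19 | (2S,3S,4R)-2-(4-hydroxy-3,5-dimethoxyphenyl)-4-(4-hydroxy-3-methoxybenzyl)oxolane-3-carboxylic acid | OC(=O)[C@H]1[C@@H](Cc2ccc(O)c(OC)c2)CO[C@@H]1c1cc(OC)c(O)c(OC)c1 | intermediate
20 | (2S,3R,4R)-[2-(4-hydroxy-3,5-dimethoxyphenyl)-4-(4-hydroxy-3-methoxybenzyl)oxolan-3-yl]methanol | OC[C@H]1[C@@H](Cc2ccc(O)c(OC)c2)CO[C@@H]1c1cc(OC)c(O)c(OC)c1 | intermediate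
21 | (E)-ferulic acid | COc1cc(/C=C/C(=O)O)ccc1O | starting material
22 | CNP0289934.1, the 9-O-(E)-feruloyl ester of 20 | COc1cc(/C=C/C(=O)OC[C@H]2[C@@H](Cc3ccc(O)c(OC)c3)CO[C@@H]2c2cc(OC)c(O)c(OC)c2)ccc1O | target

**Step count**

Total step count: 13.
Longest linear sequence: 10 steps (1, 2, 3, 4, 7, 8, 10, 11, 12, 13).

**Steps most likely to fail**

**Step 7.** Several processes could undermine the cycloaddition.
- The short-lived ylide may be trapped too slowly by a β-substituted, singly activated alkene and be lost by dimerisation or closure to the oxirane.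
- Regio- or exo selectivity may leak.
- Fluoride may epimerise the acetal centre of 10.

The fallback gives up the cycloaddition for the known tandem conjugate addition–aldol route to this lignan class. It sets out from 8 and 2 and returns at 20.
- In this mapping the acetal carbon becomes C5 instead of C7', so the other auxiliary enantiomer is needed. Compound 8 and (−)-menthol, treated as in step 6, give (5R)-5-(l-menthyloxy)-2(5H)-furanone F1.
- Commercial 4-(benzyloxy)-3-methoxybenzaldehyde and PhSH with BF3·OEt2 give the bis(phenylthio)acetal F2.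
- Lithiated F2 (n-BuLi, THF, −78 °C) adds to the β-carbon of F1 anti to the menthyloxy group. The enolate is trapped by aldehyde 2 anti to the new substituent, giving the trans-disubstituted lactone F3 (carbinol epimers).
- NiCl2·6H2O/NaBH4 removes sulfur to give the benzyl lactone F4.
- LiAlH4 reduces the lactone and the acetal carbon, with loss of menthol, to the triol F5.
- Catalytic camphorsulfonic acid in CH2Cl2 closes the oxolane by attack of the C5 hydroxyl on the C2 benzylic cation, giving the 2,3-trans dibenzyl ether F6.
- Brief hydrogenolysis (H2, 1 atm, 10% Pd/C, EtOAc) gives 20.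

**Step 11.** Hydrogenolysis may run on into the C2–O1 bond (ring opening of the oxolane) before the benzylic lactone C7'–O bond is fully cleaved. The fallback replaces surface hydrogenolysis of that bond by elimination followed by conjugate hydride addition. It sets out from 18 and returns at 19.
- Only the two aryl benzyl ethers are removed (H2, 1 atm, 10% Pd/C, EtOAc, stopped early) to give the bisphenol lactone F7.
- NaBH4 with K2CO3 in i-PrOH–THF then deprotonates the guaiacyl phenol, and the phenolate expels the carboxylate by 1,6-elimination to the p-quinone methide acid F8.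
- Hydride adds to the exocyclic carbon C7' of F8, giving 19 after acidification.
- The syringyl phenolate would have to expel an alkoxide, a far poorer leaving group, so C2–O1 should stay closed.

**Step 4.** Electrophilic chlorination or sulfenylation of the trialkoxyarene, premature loss of silicon from the transient oxocarbenium chloride, or hydrolysis on handling may consume the chloromethyl ether. The fallback reaches the same dipole with silicon and leaving group exchanged between the two termini. It sets out from 2 and returns at ylide 11, and hence at 12.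
- Aldehyde 2 and (trimethylsilyl)methanol (2.2 equiv, cat. TsOH, toluene, water removal) give the bis[(trimethylsilyl)methyl] acetal F9.
- Acetyl chloride (1 equiv, CH2Cl2, 0 °C) converts F9 into the α-chlorobenzyl (trimethylsilyl)methyl ether F10. Here the electron-rich aryl group assists, rather than endangers, the ionisation.
- Crude F10 is added to CsF and 10 in MeCN as in step 7.

**Further compounds**

F1 | step 7 | (5R)-5-(l-menthyloxy)-2(5H)-furanone | O=C1C=C[C@H](O[C@@H]2C[C@H](C)CC[C@H]2C(C)C)O1
F2 | step 7 | 1-(benzyloxy)-4-[bis(phenylsulfanyl)methyl]-2-methoxybenzene | COc1cc(C(Sc2ccccc2)Sc2ccccc2)ccc1OCc1ccccc1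
F3 | step 7 | trans-3-{[4-(benzyloxy)-3,5-dimethoxyphenyl](hydroxy)methyl}-4-{[4-(benzyloxy)-3-methoxyphenyl]bis(phenylsulfanyl)methyl}-5-(l-menthyloxy)dihydrofuran-2(3H)-one (carbinol epimers) | O=C1O[C@@H](O[C@@H]2C[C@H](C)CC[C@H]2C(C)C)[C@H](C(Sc2ccccc2)(Sc2ccccc2)c2ccc(OCc3ccccc3)c(OC)c2)[C@H]1C(O)c1cc(OC)c(OCc2ccccc2)c(OC)c1
F4 | step 7 | trans-4-[4-(benzyloxy)-3-methoxybenzyl]-3-{[4-(benzyloxy)-3,5-dimethoxyphenyl](hydroxy)methyl}-5-(l-menthyloxy)dihydrofuran-2(3H)-one | O=C1O[C@@H](O[C@@H]2C[C@H](C)CC[C@H]2C(C)C)[C@H](Cc2ccc(OCc3ccccc3)c(OC)c2)[C@H]1C(O)c1cc(OC)c(OCc2ccccc2)c(OC)c1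
F5 | step 7 | 3-[4-(benzyloxy)-3-methoxybenzyl]-2-{[4-(benzyloxy)-3,5-dimethoxyphenyl](hydroxy)methyl}butane-1,4-diol (triol) | OC[C@H](C(O)c1cc(OC)c(OCc2ccccc2)c(OC)c1)[C@H](CO)Cc1ccc(OCc2ccccc2)c(OC)c1
F6 | step 7 | (2S,3R,4R)-{4-[4-(benzyloxy)-3-methoxybenzyl]-2-[4-(benzyloxy)-3,5-dimethoxyphenyl]oxolan-3-yl}methanol | OC[C@H]1[C@@H](Cc2ccc(OCc3ccccc3)c(OC)c2)CO[C@@H]1c1cc(OC)c(OCc2ccccc2)c(OC)c1
F7 | step 11 | (3aR,6S,6aS)-6-(4-hydroxy-3,5-dimethoxyphenyl)-3-(4-hydroxy-3-methoxyphenyl)tetrahydro-1H,3H-furo[3,4-c]furan-1-one (C7' epimers) | O=C1[C@H]2[C@@H](C(c3ccc(O)c(OC)c3)O1)CO[C@@H]2c1cc(OC)c(O)c(OC)c1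
F8 | step 11 | (2S,3S,4R)-2-(4-hydroxy-3,5-dimethoxyphenyl)-4-[(3-methoxy-4-oxocyclohexa-2,5-dien-1-ylidene)methyl]oxolane-3-carboxylic acid (p-quinone methide) | OC(=O)[C@H]1[C@@H](C=C2C=CC(=O)C(OC)=C2)CO[C@@H]1c1cc(OC)c(O)c(OC)c1
F9 | step 4 | 4-(benzyloxy)-3,5-dimethoxybenzaldehyde bis[(trimethylsilyl)methyl] acetal | COc1cc(C(OC[Si](C)(C)C)OC[Si](C)(C)C)cc(OC)c1OCc1ccccc1
F10 | step 4 | (±)-α-chloro-4-(benzyloxy)-3,5-dimethoxybenzyl (trimethylsilyl)methyl ether | COc1cc(C(Cl)OC[Si](C)(C)C)cc(OC)c1OCc1ccccc1
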